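Ring A is annulated onto a ring B cyclohexenol in one flask (eremophilane numbering). The precursor is the 2-methylacetoacetate of an (R)-cyclohexenol, so the C2–C3–C4 unit hangs on the C9 oxygen as an ester. Its bis-silyl ketene acetal undergoes a Carroll-type [3,3] shift across the allylic triad C9–C10=C5 of ring B: C4 is delivered to C5, the carbinol chirality becomes the C5 quaternary centre, and the double bond moves to C9=C10, where the diosphenol later needs it. Fluoride then frees the C2 enolate, which displaces the allylic chloride on C1 and closes ring A; CO2 is lost. Oxidation of ring B and esterification finish the route.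

Key step: step 6

Remark: locants C1–C10 follow eremophilane numbering (ring A = C1–C5 and C10; ring B = C5–C10; C3 carries the ester, C4 and C5 the methyl groups, C7 the isopropylidene, C8 the ketone, C9 the enol hydroxyl). The configurations of the epoxide carbons (C9, C10) and of C7 in the epoxy ketone intermediates are not controlled and are erased in step 15.

Step 1
Reactants: 1 3-methylcyclohex-2-en-1-one
Product: 2 2-iodo-3-methylcyclohex-2-en-1-one
Conditions: I2, K2CO3, 4-(dimethylamino)pyridine (cat.), THF–H2O, rt
Reagents that add atoms: iodine, II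
Why: α-Iodination of the enone by conjugate addition of the amine catalyst, iodination of the resulting enolate and elimination of the catalyst should give the α-iodo enone.

Step 2
Reactants: 2 2-iodo-3-methylcyclohex-2-en-1-one
Product: 3 (R)-2-iodo-3-methylcyclohex-2-en-1-ol
Conditions: (S)-1-methyl-3,3-diphenyltetrahydro-1H,3H-pyrrolo[1,2-c][1,3,2]oxazaborole (10 mol %), BH3·SMe2, THF, −20 °C
Reagents that add atoms: none
Why: Corey–Bakshi–Shibata reduction, in which the iodoalkenyl side acts as the large group, so the (S)-catalyst should deliver hydride to give the (R)-allylic alcohol that sets C9.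

Step 3
Reactants: 3 (R)-2-iodo-3-methylcyclohex-2-en-1-ol; 4 (tributylstannyl)methanol
Product: 5 (R)-2-(hydroxymethyl)-3-methylcyclohex-2-en-1-ol
Conditions: Pd(PPh3)4 (5 mol %), dioxane, 90 °C
Reagents that add atoms: none
Why: Stille coupling of the alkenyl iodide with the hydroxymethyl stannane installs C1 and tolerates both free hydroxyl groups; the carbinol centre is not involved.

Step 4
Reactants: 5 (R)-2-(hydroxymethyl)-3-methylcyclohex-2-en-1-ol
Product: 7 (R)-2-(chloromethyl)-3-methylcyclohex-2-en-1-ol, via mesylate 6 (not isolated)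
Conditions: MeSO2Cl, 2,4,6-collidine, LiCl, DMF, 0 °C
Reagents that add atoms: lithium chloride, [Li+].[Cl-]
Why: The unhindered primary allylic hydroxyl should be mesylated selectively and displaced by chloride (SN2) without allylic transposition, leaving the secondary carbinol untouched.

Step 5
Reactants: 7 (R)-2-(chloromethyl)-3-methylcyclohex-2-en-1-ol; 8 ethyl 2-methyl-3-oxobutanoate
Product: 9 (1R)-2-(chloromethyl)-3-methylcyclohex-2-en-1-yl 2-methyl-3-oxobutanoate (both epimers at the acyl α-carbon)
Conditions: xylene, 135 °C, removal of EtOH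
Reagents that add atoms: none
Why: Thermal transesterification of the β-keto ester (through the acylketene) acylates the secondary alcohol under neutral conditions that spare the allylic chloride, with retention at the carbinol carbon.

Step 6
Reactants: 9 (1R)-2-(chloromethyl)-3-methylcyclohex-2-en-1-yl 2-methyl-3-oxobutanoate
Product: 13 (1R,8aR)-1,8a-dimethyl-3,4,6,7,8,8a-hexahydronaphthalen-2(1H)-one (the 4R,5R 3-oxo-9(10)-ene), via bis-silyl ketene acetal 10 (not isolated), via rearranged silyl ester 11 (not isolated), via beta-keto acid 12 (not isolated)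
Conditions: LiN(iPr)2 (2.3 equiv), Me3SiCl, THF, −78 → 60 °C; then Bu4N[Ph3SiF2], 0 °C → rt; then 1 M HCl, 40 °C
Reagents that add atoms: none
Why: Double deprotonation with silylation in situ gives the O-allyl bis-silyl ketene acetal 10, which undergoes an Ireland-type ester-enolate Carroll [3,3] rearrangement through the cyclohexenyl ester; the closest known reactions are the dianionic Carroll rearrangement of allyl acetoacetates and Ireland–Claisen rearrangements of 3-methylcyclohex-2-enyl esters that build vicinal quaternary centres. The C4–C5 bond forms suprafacially on the ring face that carried the C9–O bond, so the carbinol configuration from step 2 is transferred to the C5 quaternary centre while the double bond shifts to C9=C10. Fluoride then cleaves the silyl enol ether of 11 to the regiodefined C2 enolate, which displaces the primary allylic chloride at C1 in a 6-(enolendo)-exo-tet C-alkylation that closes ring A. Acidification gives β-keto acid 12, which loses CO2; the enol should be protonated at C4 anti to the axial C5 methyl, placing the C4 methyl equatorial and cis to it. The step needs rearrangement before alkylation and attack at C1 rather than at C9 or through oxygen: the silyl ketene acetal and silyl enol ether do not alkylate the chloride until fluoride is added, and the primary terminus and the six-membered transition state direct the enolate carbon to C1.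

Step 7
Reactants: 13 (1R,8aR)-1,8a-dimethyl-3,4,6,7,8,8a-hexahydronaphthalen-2(1H)-one
Product: 14 (1R,2R,8aR)-1,8a-dimethyl-1,2,3,4,6,7,8,8a-octahydronaphthalen-2-ol
Conditions: Li, NH3 (l), THF, t-BuOH, −78 °C; NH4Cl
Reagents that add atoms: none
Why: Dissolving-metal reduction of the ketone should give the thermodynamically preferred equatorial C3 alcohol (trans to the C4 methyl, no 1,3-diaxial contact with the C5 methyl) and leave the isolated trisubstituted alkene untouched.

Step 8
Reactants: 14 (1R,2R,8aR)-1,8a-dimethyl-1,2,3,4,6,7,8,8a-octahydronaphthalen-2-ol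
Product: 15 (4aR,5R,6R)-6-hydroxy-4a,5-dimethyl-4,4a,5,6,7,8-hexahydronaphthalen-2(3H)-one
Conditions: Rh2(cap)4 (dirhodium tetrakis(caprolactamate), 1 mol %), t-BuOOH (70% in H2O), K2CO3, CH2Cl2, rt
Reagents that add atoms: tert-butyl hydroperoxide, CC(C)(C)OO
Why: Radical allylic oxidation should attack the CH2 next to the CH= terminus (C8), as in the 7-oxidation of 5-ene steroids, to give the C8 ketone conjugated with C9=C10, while the saturated secondary alcohol survives.

Step 9
Reactants: 15 (4aR,5R,6R)-6-hydroxy-4a,5-dimethyl-4,4a,5,6,7,8-hexahydronaphthalen-2(3H)-one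
Product: 16 (4aR,5R,6R)-1,8a-epoxy-6-hydroxy-4a,5-dimethyloctahydronaphthalen-2(1H)-one (the 9,10-epoxy-8-ketone)
Conditions: H2O2 (30%), NaOH, MeOH, 0 °C
Reagents that add atoms: hydrogen peroxide, OO
Why: Weitz–Scheffer nucleophilic epoxidation of the β,β-disubstituted enone, as for 4-en-3-one steroids; the epoxide configuration is of no consequence.

Step 10
Reactants: 16 the 9,10-epoxy-8-ketone; 17 acetone
Product: 19 the C7 (2-hydroxypropan-2-yl) derivative of 16, via dilithium enolate 18 (not isolated)
Conditions: LiN(iPr)2 (2.2 equiv), THF, −78 °C; acetone; AcOH, −78 °C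
Reagents that add atoms: none
Why: Kinetic deprotonation at C7, the only enolisable position of the epoxy ketone, followed by aldol addition to acetone at low temperature; the new C7 centre is removed later.

Step 11
Reactants: 20 3-methylfuran-2(5H)-one; 21 4-methoxybenzyl chloride
Product: 23 4-methoxybenzyl (Z)-4-hydroxy-2-methylbut-2-enoate, via sodium hydroxy carboxylate 22 (not isolated)
Conditions: NaOH (1.0 equiv), H2O–THF, rt; evaporation; 21, DMF, rt
Reagents that add atoms: sodium hydroxide, [Na+].[OH-]
Why: Saponification of the butenolide gives the (Z)-hydroxy carboxylate, and O-alkylation of the carboxylate keeps the Z geometry inherited from the ring.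

Step 12
Reactants: 23 4-methoxybenzyl (Z)-4-hydroxy-2-methylbut-2-enoate; 24 angelic acid, (Z)-2-methylbut-2-enoic acid
Product: 25 4-methoxybenzyl (Z)-2-methyl-4-{[(Z)-2-methylbut-2-enoyl]oxy}but-2-enoate
Conditions: PPh3, diisopropyl azodicarboxylate, THF, 0 °C
Reagents that add atoms: none
Why: Mitsunobu esterification, in which the angelate anion displaces the activated primary allylic alcohol, so the acid is never activated at its carbonyl and both Z double bonds should be preserved.

Step 13
Reactants: 25 4-methoxybenzyl (Z)-2-methyl-4-{[(Z)-2-methylbut-2-enoyl]oxy}but-2-enoate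
Product: 26 (Z)-2-methyl-4-{[(Z)-2-methylbut-2-enoyl]oxy}but-2-enoic acid
Conditions: CF3CO2H, anisole, CH2Cl2, 0 °C
Reagents that add atoms: none
Why: Acidolysis of the 4-methoxybenzyl ester with capture of the benzylic cation by anisole should free the acid without touching the allylic angelate.

Step 14
Reactants: 19 the C7 (2-hydroxypropan-2-yl) epoxy ketone; 26 (Z)-2-methyl-4-{[(Z)-2-methylbut-2-enoyl]oxy}but-2-enoic acid
Product: 28 the C3 ester of 19 with acid 26, via mixed anhydride 27 (not isolated)
Conditions: 2,4,6-Cl3C6H2COCl, Et3N, toluene, rt; then 19, 4-(dimethylamino)pyridine, rt → 40 °C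
Reagents that add atoms: none
Why: Yamaguchi esterification through the mixed anhydride should acylate the secondary C3 hydroxyl only, since the tertiary alcohol is unreactive and no enol hydroxyl is present yet.

Step 15
Reactants: 28 the C3 ester of 19 with acid 26
Product: 30 CNP0301409.1 [(4aR,5R,6R)-1-hydroxy-4a,5-dimethyl-2-oxo-3-(propan-2-ylidene)-2,3,4,4a,5,6,7,8-octahydronaphthalen-6-yl (Z)-2-methyl-4-{[(Z)-2-methylbut-2-enoyl]oxy}but-2-enoate], via diosphenol carbinol 29 (not isolated)
Conditions: p-TsOH·H2O (0.3 equiv), toluene, 50 °C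
Reagents that add atoms: none
Why: Acid should open the epoxide at the tertiary C10 and loss of the C9 proton gives the diosphenol 29 (the 4,5-epoxy-3-ketone to 4-hydroxy-4-en-3-one rearrangement known from steroids), after which the tertiary aldol loses water to give the conjugated isopropylidene ketone.

Compound list
1 | 3-methylcyclohex-2-en-1-one | CC1=CC(=O)CCC1 | starting material
2 | 2-iodo-3-methylcyclohex-2-en-1-one | CC1=C(I)C(=O)CCC1 | intermediate
3 | (R)-2-iodo-3-methylcyclohex-2-en-1-ol | O[C@@H]1CCCC(C)=C1I | intermediate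
4 | (tributylstannyl)methanol | CCCC[Sn](CCCC)(CCCC)CO | starting material
5 | (R)-2-(hydroxymethyl)-3-methylcyclohex-2-en-1-ol | O[C@@H]1CCCC(C)=C1CO | intermediate
6 | [(6R)-6-hydroxy-2-methylcyclohex-1-en-1-yl]methyl methanesulfonate | O[C@@H]1CCCC(C)=C1COS(C)(=O)=O | intermediate
7 | (R)-2-(chloromethyl)-3-methylcyclohex-2-en-1-ol | O[C@@H]1CCCC(C)=C1CCl | intermediate
8 | ethyl 2-methyl-3-oxobutanoate | CCOC(=O)C(C)C(C)=O | starting material
9 | (1R)-2-(chloromethyl)-3-methylcyclohex-2-en-1-yl 2-methyl-3-oxobutanoate | CC(=O)C(C)C(=O)O[C@@H]1CCCC(C)=C1CCl | intermediate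
10 | 1-{[(1R)-2-(chloromethyl)-3-methylcyclohex-2-en-1-yl]oxy}-2-methyl-1,3-bis(trimethylsilyloxy)buta-1,3-diene | C=C(O[Si](C)(C)C)C(C)=C(O[Si](C)(C)C)O[C@@H]1CCCC(C)=C1CCl | intermediate
11 | trimethylsilyl 2-[(1R)-2-(chloromethyl)-1-methylcyclohex-2-en-1-yl]-2-methyl-3-(trimethylsilyloxy)but-3-enoate | ClCC1=CCCC[C@]1(C)C(C)(C(=O)O[Si](C)(C)C)C(=C)O[Si](C)(C)C | intermediate
12 | (8aS)-1,8a-dimethyl-2-oxo-1,2,3,4,6,7,8,8a-octahydronaphthalene-1-carboxylic acid (C1 not defined) | O=C1CCC2=CCCC[C@]2(C)C1(C)C(=O)O | intermediate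
13 | (1R,8aR)-1,8a-dimethyl-3,4,6,7,8,8a-hexahydronaphthalen-2(1H)-one | O=C1CCC2=CCCC[C@]2(C)[C@H]1C | intermediate
14 | (1R,2R,8aR)-1,8a-dimethyl-1,2,3,4,6,7,8,8a-octahydronaphthalen-2-ol | O[C@@H]1CCC2=CCCC[C@]2(C)[C@H]1C | intermediate
15 | (4aR,5R,6R)-6-hydroxy-4a,5-dimethyl-4,4a,5,6,7,8-hexahydronaphthalen-2(3H)-one | O[C@@H]1CCC2=CC(=O)CC[C@]2(C)[C@H]1C | intermediate
16 | (4aR,5R,6R)-1,8a-epoxy-6-hydroxy-4a,5-dimethyloctahydronaphthalen-2(1H)-one | O[C@@H]1CCC23OC2C(=O)CC[C@]3(C)[C@H]1C | intermediate
17 | acetone | CC(C)=O | starting material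
18 | dilithium alkoxide enolate of 16 | [Li+].[Li+].[O-][C@@H]1CCC23OC2C([O-])=CC[C@]3(C)[C@H]1C | intermediate
19 | (4aR,5R,6R)-1,8a-epoxy-6-hydroxy-3-(2-hydroxypropan-2-yl)-4a,5-dimethyloctahydronaphthalen-2(1H)-one | O[C@@H]1CCC23OC2C(=O)C(C(C)(C)O)C[C@]3(C)[C@H]1C | intermediate
20 | 3-methylfuran-2(5H)-one | CC1=CCOC1=O | starting material
21 | 4-methoxybenzyl chloride | COc1ccc(CCl)cc1 | starting material
22 | sodium (Z)-4-hydroxy-2-methylbut-2-enoate | [Na+].OC/C=C(/C)C([O-])=O | intermediate
23 | 4-methoxybenzyl (Z)-4-hydroxy-2-methylbut-2-enoate | OC/C=C(/C)C(=O)OCc1ccc(OC)cc1 | intermediate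
24 | angelic acid, (Z)-2-methylbut-2-enoic acid | C/C=C(/C)C(=O)O | starting material
25 | 4-methoxybenzyl (Z)-2-methyl-4-{[(Z)-2-methylbut-2-enoyl]oxy}but-2-enoate | C/C=C(/C)C(=O)OC/C=C(/C)C(=O)OCc1ccc(OC)cc1 | intermediate
26 | (Z)-2-methyl-4-{[(Z)-2-methylbut-2-enoyl]oxy}but-2-enoic acid | C/C=C(/C)C(=O)OC/C=C(/C)C(=O)O | intermediate
27 | mixed anhydride of 26 and 2,4,6-trichlorobenzoic acid | C/C=C(/C)C(=O)OC/C=C(/C)C(=O)OC(=O)c1c(Cl)cc(Cl)cc1Cl | intermediate
28 | C3 ester of epoxy ketone carbinol 19 with acid 26 | C/C=C(/C)C(=O)OC/C=C(/C)C(=O)O[C@@H]1CCC23OC2C(=O)C(C(C)(C)O)C[C@]3(C)[C@H]1C | intermediate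
29 | C3 ester of the 9-hydroxy-9(10)-en-8-one bearing the C7 (2-hydroxypropan-2-yl) group | C/C=C(/C)C(=O)OC/C=C(/C)C(=O)O[C@@H]1CCC2=C(O)C(=O)C(C(C)(C)O)C[C@]2(C)[C@H]1C | intermediate
30 | CNP0301409.1 | C/C=C(/C)C(=O)OC/C=C(/C)C(=O)O[C@@H]1CCC2=C(O)C(=O)C(=C(C)C)C[C@]2(C)[C@H]1C | target

Total step count: 15. Longest linear sequence: 12 steps (steps 1–10, 14 and 15); steps 11–13 prepare the side-chain acid in parallel.

Steps most likely to fail

1. Step 6. The sigmatropic shift joins two fully substituted carbons and may be slow, so the ketene acetal may be hydrolysed or decompose before it rearranges. The ring closure may go through oxygen or at C9. Facial control in the protonation at C4 may be lost. The fallback sets out from diol 5 and returns at ketone 13; both bonds are still made in one flask, but ring A is closed through a π-allyl palladium complex instead of a chloride displacement. Selective acylation of the primary hydroxyl (pivaloyl chloride, pyridine, −20 °C) would give [(6R)-6-hydroxy-2-methylcyclohex-1-en-1-yl]methyl pivalate F1. Transesterification with 8 (4-(dimethylamino)pyridine cat., toluene, reflux) would give (1R)-3-methyl-2-(pivaloyloxymethyl)cyclohex-2-en-1-yl 2-methyl-3-oxobutanoate F2. F2 would be converted into its dianion (LiN(iPr)2, 2.3 equiv, THF, −78 → 65 °C), which undergoes the dianionic Carroll rearrangement. Pd(PPh3)4 (5 mol %) would then be added so that the C2 lithium enolate attacks the allyl palladium complex formed from the allylic pivalate at C1. Acidification with loss of CO2 leads to 13.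

2. Step 15. The acid may isomerise the two Z 2-methylbut-2-enoate units, cause retro-aldol loss of acetone instead of dehydration, or induce acyl migration with ring contraction of the epoxy ketone. The fallback sets out from 19 and returns at 30; it moves the acid treatment in front of the esterification and protects the enol. Treatment of 19 with p-TsOH·H2O in toluene would give (4aR,5R,6R)-1,6-dihydroxy-4a,5-dimethyl-3-(propan-2-ylidene)-4,4a,5,6,7,8-hexahydronaphthalen-2(3H)-one F3 with loss of water. Selective silylation of the more acidic enol hydroxyl (t-BuMe2SiCl, Et3N, CH2Cl2) would give the enol silyl ether F4. Yamaguchi esterification of the C3 hydroxyl with 26 would give the silyl-protected ester F5, and HF·pyridine in THF would release 30.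

3. Step 8. The free C3 carbinol may be over-oxidised, or hydrogen abstraction may compete at C1, the other allylic position. The fallback sets out from 14 and returns at 15; it uses a protecting group and a stoichiometric chromium oxidant. Silylation (t-BuMe2SiCl, imidazole, DMF) would give the tert-butyldimethylsilyl ether of 14 F6. Oxidation with CrO3·3,5-dimethylpyrazole in CH2Cl2 at −20 °C would give the silyl ether of enone 15 F7, and HF·pyridine would return 15.

Further compounds
F1 | step 6 | [(6R)-6-hydroxy-2-methylcyclohex-1-en-1-yl]methyl pivalate | O[C@@H]1CCCC(C)=C1COC(=O)C(C)(C)C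
F2 | step 6 | (1R)-3-methyl-2-(pivaloyloxymethyl)cyclohex-2-en-1-yl 2-methyl-3-oxobutanoate | CC(=O)C(C)C(=O)O[C@@H]1CCCC(C)=C1COC(=O)C(C)(C)C
F3 | step 15 | (4aR,5R,6R)-1,6-dihydroxy-4a,5-dimethyl-3-(propan-2-ylidene)-4,4a,5,6,7,8-hexahydronaphthalen-2(3H)-one | O[C@@H]1CCC2=C(O)C(=O)C(=C(C)C)C[C@]2(C)[C@H]1C
F4 | step 15 | enol tert-butyldimethylsilyl ether of F3 | O[C@@H]1CCC2=C(O[Si](C)(C)C(C)(C)C)C(=O)C(=C(C)C)C[C@]2(C)[C@H]1C
F5 | step 15 | C3 ester of F4 with acid 26 | C/C=C(/C)C(=O)OC/C=C(/C)C(=O)O[C@@H]1CCC2=C(O[Si](C)(C)C(C)(C)C)C(=O)C(=C(C)C)C[C@]2(C)[C@H]1C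
F6 | step 8 | tert-butyldimethylsilyl ether of 14 | CC(C)(C)[Si](C)(C)O[C@@H]1CCC2=CCCC[C@]2(C)[C@H]1C
F7 | step 8 | tert-butyldimethylsilyl ether of 15 | CC(C)(C)[Si](C)(C)O[C@@H]1CCC2=CC(=O)CC[C@]2(C)[C@H]1C
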